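**Plan**

- Retrosynthesis: the last cut hydrolyses four C–N bonds, so each 1,5-dialdehyde side chain goes back to an N-methoxycarbonyl-1,4-dihydropyridine. The next cut breaks both chain C2–C3 bonds (acetate CH2 to pyridine C4), leaving a core diacetate, 3-vinylpyridine and methyl chloroformate. The core is then cut at its ring–CH2O, ring–CH3 and ring–malonyl bonds back to an enantiopure acetoxycyclopentenol.
- Enabling feature: in each side chain the run CHO–C4–C3–CH2–CHO (C3 the stereocentre, C4 carrying the C5=C6 ethylidene) is C2–C3–C4–C5–C6 of a 3-vinylpyridine ring. Its nitrogen is excised and its vinyl group becomes chain C5–C6.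
- Forward order: the cyclopentane ring is bought and no ring of the target is made. Malonate is attached by Pd allylic alkylation; vinyl (latent CH2OH) and methyl are added by conjugate addition–alkylation of the derived enone; the ring oxygen is set by reduction and inversion. The diacetate becomes a bis(silyl ketene acetal), both chains are joined in one double dearomative addition, and aqueous acid unmasks everything.
- Stereochemistry: the malonyl-bearing ring carbon comes from the acetoxycyclopentenol (net retention) and relays trans to the vinyl and then the methyl centre. The carbinol centre comes from face-selective hydride delivery followed by Mitsunobu inversion. The two side-chain centres come from a chiral thiourea–chloride ion pair, and both enals settle as the (E) isomers.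

Key step: step 11

Assumption: the sense of induction of the thiourea at pyridinium C4 cannot be predicted with confidence. The catalyst enantiomer that gives the (4R) centres is taken, written here as the (S)-tert-leucine/(1R,2R)-diamine form; the catalyst is a separately prepared reagent and is not counted.
Remark: the target is treated as the open tetra-aldehyde diol; reversible hydrate or hemiacetal forms are not considered.

**Route**

Step 1
Reactants: 1 (1S,4R)-cis-4-acetoxycyclopent-2-en-1-ol; 2 dimethyl malonate
Product: 4 dimethyl 2-[(1R,4S)-4-hydroxycyclopent-2-en-1-yl]propanedioate, via sodium dimethyl malonate 3 (not isolated)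
Conditions: 2 (1.5 equiv), NaH, THF, 0 °C; then 1, Pd(PPh3)4 (3 mol%), THF, rt
Reagents that add atoms: none
Why: Tsuji–Trost allylic alkylation, in which zerovalent palladium ionises the acetate with inversion and the soft malonate anion attacks the allyl terminus remote from the hydroxyl anti to the metal, so the C–C bond forms with net retention and the cis-1,4 product carries the (R) ring centre.

Step 2
Reactants: 4 dimethyl 2-[(1R,4S)-4-hydroxycyclopent-2-en-1-yl]propanedioate
Product: 5 2-[(1R,4S)-4-hydroxycyclopent-2-en-1-yl]propane-1,3-diol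
Conditions: LiAlH4, THF, 0 °C → reflux; aq. KNaC4H4O6 (potassium sodium tartrate)
Reagents that add atoms: none
Why: Hydride reduction of both esters of a monoalkylmalonate to the 2-substituted propane-1,3-diol is standard and touches neither stereocentre nor the isolated alkene.

Step 3
Reactants: 5 2-[(1R,4S)-4-hydroxycyclopent-2-en-1-yl]propane-1,3-diol
Product: 6 (1S,4R)-4-(2,2-dimethyl-1,3-dioxan-5-yl)cyclopent-2-en-1-ol
Conditions: Me2C(OMe)2, PPTS (cat.), acetone, rt
Reagents that add atoms: 2,2-dimethoxypropane, COC(C)(C)OC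
Why: Acid-catalysed transketalisation closes the six-membered acetonide on the 1,3-diol only, because the ring hydroxyl has no partner for a cyclic ketal, and the mild pyridinium acid spares the allylic alcohol.

Step 4
Reactants: 6 (1S,4R)-4-(2,2-dimethyl-1,3-dioxan-5-yl)cyclopent-2-en-1-ol
Product: 7 (4R)-4-(2,2-dimethyl-1,3-dioxan-5-yl)cyclopent-2-en-1-one
Conditions: MnO2, CH2Cl2, rt
Reagents that add atoms: none
Why: Allylic alcohol oxidation with MnO2 under neutral conditions gives the enone without enolising the gamma stereocentre.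

Step 5
Reactants: 7 (4R)-4-(2,2-dimethyl-1,3-dioxan-5-yl)cyclopent-2-en-1-one
Product: 9 (2R,3S,4R)-4-(2,2-dimethyl-1,3-dioxan-5-yl)-2-methyl-3-vinylcyclopentan-1-one, via bromomagnesium enolate 8 (not isolated)
Conditions: CH2=CHMgBr, CuBr·SMe2 (20 mol%), THF, −78 °C; then MeI, DMPU, −78 → 0 °C
Reagents that add atoms: vinylmagnesium bromide, C=C[Mg]Br; iodomethane, CI
Why: Copper-catalysed conjugate addition followed by enolate alkylation (three-component coupling of a cyclopentenone) places the vinyl group at C3 anti to the C4 dioxanyl group and the methyl group at C2 anti to the new vinyl group, giving the all-trans 2,3,4 pattern.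

Step 6
Reactants: 9 (2R,3S,4R)-4-(2,2-dimethyl-1,3-dioxan-5-yl)-2-methyl-3-vinylcyclopentan-1-one
Product: 10 (1S,2R,3S,4R)-4-(2,2-dimethyl-1,3-dioxan-5-yl)-2-methyl-3-vinylcyclopentan-1-ol
Conditions: LiBH(s-Bu)3 (L-Selectride), THF, −78 °C; aq. NH4Cl
Reagents that add atoms: none
Why: Ketone reduction with a bulky trialkylborohydride delivers hydride to the face opposite the adjacent methyl group (and the C4 dioxanyl group), so the hydroxyl ends up cis to the methyl, (1S).

Step 7
Reactants: 10 (1S,2R,3S,4R)-4-(2,2-dimethyl-1,3-dioxan-5-yl)-2-methyl-3-vinylcyclopentan-1-ol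
Product: 11 (1R,2R,3S,4R)-4-(2,2-dimethyl-1,3-dioxan-5-yl)-2-methyl-3-vinylcyclopentyl acetate
Conditions: PPh3, DIAD, AcOH, THF, 0 °C → rt
Reagents that add atoms: acetic acid, CC(=O)O
Why: Mitsunobu reaction, in which acetate displaces the oxyphosphonium group in an SN2 step with inversion and so places the acetoxy group trans to the methyl group as the target requires, (1R).

Step 8
Reactants: 11 (1R,2R,3S,4R)-4-(2,2-dimethyl-1,3-dioxan-5-yl)-2-methyl-3-vinylcyclopentyl acetate
Product: 13 (1R,2R,3S,4R)-4-(2,2-dimethyl-1,3-dioxan-5-yl)-3-(hydroxymethyl)-2-methylcyclopentyl acetate, via aldehyde 12 (not isolated)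
Conditions: O3, CH2Cl2/MeOH, −78 °C; then NaBH4, −78 → 0 °C
Reagents that add atoms: ozone, [O-][O+]=O
Why: Ozonolysis with reductive borohydride work-up turns the vinyl group into the hydroxymethyl arm without epimerising the adjacent centre, since the aldehyde is reduced as it is released, and an acetyl shift between the two oxygens would be harmless because both are acetylated next.

Step 9
Reactants: 13 (1R,2R,3S,4R)-4-(2,2-dimethyl-1,3-dioxan-5-yl)-3-(hydroxymethyl)-2-methylcyclopentyl acetate
Product: 14 [(1S,2R,3R,5R)-3-acetoxy-5-(2,2-dimethyl-1,3-dioxan-5-yl)-2-methylcyclopentyl]methyl acetate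
Conditions: Ac2O, pyridine, DMAP (cat.), CH2Cl2, rt
Reagents that add atoms: acetic anhydride, CC(=O)OC(C)=O
Why: DMAP-catalysed acylation of the primary alcohol completes the diacetate whose two methyl groups become the nucleophilic carbons of the key step.

Step 10
Reactants: 14 [(1S,2R,3R,5R)-3-acetoxy-5-(2,2-dimethyl-1,3-dioxan-5-yl)-2-methylcyclopentyl]methyl acetate
Product: 16 acetonide-protected core bis(O-tert-butyldimethylsilyl ketene acetal), via dilithium bis-enolate 15 (not isolated)
Conditions: LiN(i-Pr)2 (2.4 equiv), THF, −78 °C; then TBSCl, DMPU, −78 °C → rt; pentane, filtration, no aqueous work-up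
Reagents that add atoms: tert-butyldimethylsilyl chloride, CC(C)(C)[Si](C)(C)Cl
Why: Kinetic ester enolisation followed by O-silylation gives the bis(ketene acetal), the tert-butyldimethylsilyl group with a dipolar cosolvent being chosen because acetate enolates are silylated largely on carbon by Me3SiCl, and the acetonide is inert to the base.

Step 11
Reactants: 16 acetonide-protected core bis(O-tert-butyldimethylsilyl ketene acetal); 17 3-vinylpyridine; 18 methyl chloroformate
Product: 20 acetonide-protected core bis{2-[(4R)-1-(methoxycarbonyl)-3-vinyl-1,4-dihydropyridin-4-yl]acetate}, via N-methoxycarbonyl-3-vinylpyridinium chloride 19 (not isolated)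
Conditions: 17 (2.5 equiv), 18 (2.3 equiv), MTBE, 0 °C; then thiourea T (20 mol%), 16, −78 → −60 °C; T = 1-[(1R,2R)-2-(2-methyl-5-phenylpyrrol-1-yl)cyclohexyl]-3-[(2S)-1-(diisobutylamino)-3,3-dimethyl-1-oxobutan-2-yl]thiourea
Reagents that add atoms: none
Why: Proposed new method: 18 acylates the nitrogen of 17 to give the pyridinium chloride 19, the thiourea binds the chloride so that the cation sits in a chiral ion pair, each ketene acetal carbon of 16 then attacks C4 of one pyridinium ion and the bound chloride takes the silyl group as TBSCl, which frees the catalyst and leaves an N-acyl-1,4-dihydropyridine (a bis-enecarbamate) that is no longer electrophilic. The closest known reaction types are the uncatalysed C4-selective addition of silyl ketene acetals to N-alkoxycarbonylpyridinium salts and the thiourea anion-binding-catalysed enantioselective acyl-Mannich dearomatisation of isoquinolines and pyridines; their merger at C4 of a 3-substituted pyridinium ion, run twice on one bis-nucleophile, is untested. No ring is closed: the step makes only the two chain C2–C3 bonds. The two new stereocentres (C4 of each dihydropyridine, both R) are set by the catalyst-bound ion pair, since the core stereocentres lie four and five bonds away and the two additions are independent events. The step needs C4 over C2/C6 attack and one pyridinium face at each site: the soft, neutral ketene acetal reacts under orbital control at C4, C2 is flanked by both the vinyl and the carbamoyl group, C6 attack is the competitor to watch, and the 3-vinyl group is meta to nitrogen and so is not a Michael acceptor. Forming 19 first with a slight excess of 17 leaves no free chloroformate to acylate the ketene acetal.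

Step 12
Reactants: 20 acetonide-protected core bis{2-[(4R)-1-(methoxycarbonyl)-3-vinyl-1,4-dihydropyridin-4-yl]acetate}
Product: 21 CNP0313563.1
Conditions: 1 M aq. HCl, THF, 0 °C → rt
Reagents that add atoms: water, O
Why: Proposed new method: aqueous acid protonates each enecarbamate on carbon (ring C5, and the 3-vinyl dienecarbamate at the vinyl terminus so that the conjugated N-acyliminium ion forms), water adds to the iminium carbons and the N-acyl hemiaminals collapse with loss of methyl carbamate to give the two aldehydes of each chain with the 2-ethylidene group in its thermodynamically preferred (E) form, while the same acid hydrolyses the acetonide and the non-enolisable chain C3 centres are untouched; the closest known reaction types are the acid hydrolysis of enamides and enecarbamates to carbonyl compounds and of 1-acylamino-1,3-dienes to conjugated enals.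

**Compound list**

1 | (1S,4R)-cis-4-acetoxycyclopent-2-en-1-ol | CC(=O)O[C@@H]1C[C@H](O)C=C1 | starting material
2 | dimethyl malonate | COC(=O)CC(=O)OC | starting material
3 | sodium dimethyl malonate | COC(=O)[CH-]C(=O)OC.[Na+] | intermediate
4 | dimethyl 2-[(1R,4S)-4-hydroxycyclopent-2-en-1-yl]propanedioate (cis) | COC(=O)C(C(=O)OC)[C@@H]1C[C@H](O)C=C1 | intermediate
5 | 2-[(1R,4S)-4-hydroxycyclopent-2-en-1-yl]propane-1,3-diol | OCC(CO)[C@@H]1C[C@H](O)C=C1 | intermediate
6 | (1S,4R)-4-(2,2-dimethyl-1,3-dioxan-5-yl)cyclopent-2-en-1-ol | CC1(C)OCC(CO1)[C@@H]2C[C@H](O)C=C2 | intermediate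
7 | (4R)-4-(2,2-dimethyl-1,3-dioxan-5-yl)cyclopent-2-en-1-one | CC1(C)OCC(CO1)[C@@H]2CC(=O)C=C2 | intermediate
8 | bromomagnesium (3S,4R)-4-(2,2-dimethyl-1,3-dioxan-5-yl)-3-vinylcyclopent-1-en-1-olate | CC1(C)OCC(CO1)[C@@H]2CC(O[Mg]Br)=C[C@H]2C=C | intermediate
9 | (2R,3S,4R)-4-(2,2-dimethyl-1,3-dioxan-5-yl)-2-methyl-3-vinylcyclopentan-1-one (all-trans) | CC1(C)OCC(CO1)[C@@H]2CC(=O)[C@H](C)[C@H]2C=C | intermediate
10 | (1S,2R,3S,4R)-4-(2,2-dimethyl-1,3-dioxan-5-yl)-2-methyl-3-vinylcyclopentan-1-ol (OH cis to methyl) | CC1(C)OCC(CO1)[C@@H]2C[C@H](O)[C@H](C)[C@H]2C=C | intermediate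
11 | (1R,2R,3S,4R)-4-(2,2-dimethyl-1,3-dioxan-5-yl)-2-methyl-3-vinylcyclopentyl acetate (OAc trans to methyl) | CC1(C)OCC(CO1)[C@@H]2C[C@@H](OC(C)=O)[C@H](C)[C@H]2C=C | intermediate
12 | (1R,2R,3S,4S)-4-(2,2-dimethyl-1,3-dioxan-5-yl)-3-formyl-2-methylcyclopentyl acetate | CC1(C)OCC(CO1)[C@@H]2C[C@@H](OC(C)=O)[C@H](C)[C@H]2C=O | intermediate
13 | (1R,2R,3S,4R)-4-(2,2-dimethyl-1,3-dioxan-5-yl)-3-(hydroxymethyl)-2-methylcyclopentyl acetate | CC1(C)OCC(CO1)[C@@H]2C[C@@H](OC(C)=O)[C@H](C)[C@H]2CO | intermediate
14 | [(1S,2R,3R,5R)-3-acetoxy-5-(2,2-dimethyl-1,3-dioxan-5-yl)-2-methylcyclopentyl]methyl acetate | CC(=O)OC[C@@H]1[C@@H](C)[C@H](OC(C)=O)C[C@H]1C2COC(C)(C)OC2 | intermediate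
15 | dilithium bis-enolate of 14 (each acetate as CH2=C(OLi)O–) | C=C(O[Li])OC[C@@H]1[C@@H](C)[C@H](OC(=C)O[Li])C[C@H]1C2COC(C)(C)OC2 | intermediate
16 | acetonide-protected core bis(O-tert-butyldimethylsilyl ketene acetal): 14 with each CH3C(=O)O– replaced by CH2=C(OSiMe2t-Bu)O–, core (1S,2R,3R,5R) | C=C(O[Si](C)(C)C(C)(C)C)OC[C@@H]1[C@@H](C)[C@H](OC(=C)O[Si](C)(C)C(C)(C)C)C[C@H]1C2COC(C)(C)OC2 | intermediate
17 | 3-vinylpyridine | C=Cc1cccnc1 | starting material
18 | methyl chloroformate | COC(=O)Cl | starting material
19 | N-methoxycarbonyl-3-vinylpyridinium chloride | C=Cc1ccc[n+](C(=O)OC)c1.[Cl-] | intermediate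
20 | [(1S,2R,3R,5R)-5-(2,2-dimethyl-1,3-dioxan-5-yl)-3-({2-[(4R)-1-(methoxycarbonyl)-3-vinyl-1,4-dihydropyridin-4-yl]acetyl}oxy)-2-methylcyclopentyl]methyl 2-[(4R)-1-(methoxycarbonyl)-3-vinyl-1,4-dihydropyridin-4-yl]acetate | C=CC1=CN(C(=O)OC)C=C[C@H]1CC(=O)OC[C@@H]2[C@@H](C)[C@H](OC(=O)C[C@@H]3C=CN(C(=O)OC)C=C3C=C)C[C@H]2C4COC(C)(C)OC4 | intermediate
21 | CNP0313563.1, [(1S,2R,3R,5R)-5-(1,3-dihydroxypropan-2-yl)-3-{[(3S,4E)-4-formyl-3-(2-oxoethyl)hex-4-enoyl]oxy}-2-methylcyclopentyl]methyl (3S,4E)-4-formyl-3-(2-oxoethyl)hex-4-enoate | C/C=C(/C=O)[C@@H](CC=O)CC(=O)OC[C@@H]1[C@@H](C)[C@H](OC(=O)C[C@H](CC=O)/C(C=O)=C\C)C[C@H]1C(CO)CO | target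

**Step count and risks**

Total: 12 steps. Longest linear sequence: 12 steps (1 → 21); 17 and 18 enter at step 11.

Steps most likely to fail:

1. Step 11 (proposed new method). The ketene acetal may attack C6 or C2 instead of C4, facial control by the catalyst may be weak or differ between the two sites so that inseparable diastereomers form, and ketene acetal may be lost by C-acylation or protodesilylation. The fallback uses known reactions only, sets out from 13, 17 and 18 and rejoins the route at 20. Methanolysis of 13 (K2CO3, MeOH) gives the acetonide-protected core diol (1R,2R,3S,4R)-4-(2,2-dimethyl-1,3-dioxan-5-yl)-3-(hydroxymethyl)-2-methylcyclopentan-1-ol F1. The pyridinium salt 19 is made from 17 and 18 as before and treated, without catalyst, with 1,1-bis(trimethylsilyloxy)ethene F2 (from trimethylsilyl acetate, LiN(i-Pr)2, Me3SiCl). This is the known C4-selective addition of bis(silyl) ketene acetals to N-alkoxycarbonylpyridinium salts, and aqueous work-up gives racemic 2-[1-(methoxycarbonyl)-3-vinyl-1,4-dihydropyridin-4-yl]acetic acid F3, from which any regioisomer is removed at this small-molecule stage. Preparative chromatography on a chiral stationary phase gives 2-[(4R)-1-(methoxycarbonyl)-3-vinyl-1,4-dihydropyridin-4-yl]acetic acid F4. Twofold Steglich esterification of F1 with F4 (EDC·HCl, DMAP, CH2Cl2) gives 20.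

2. Step 12 (proposed new method). Hydrolysis may stall at the cyclic N-acyl hemiaminal stage, and the aldehydes freed first may undergo acid-promoted aldol condensation or oligomerisation before the carbamate is released. The fallback uses known reactions only, sets out from 13 and 17 and rejoins at 21; it replaces the acid-stable methyl carbamate by a reductively removable one, so that the nitrogen leaves from a plain enamine. The core diol F1 and the ketene acetal F2 are made as in the first fallback. 17 is acylated with 2,2,2-trichloroethyl chloroformate to N-(2,2,2-trichloroethoxycarbonyl)-3-vinylpyridinium chloride F5, which F2 converts without catalyst into racemic 2-[1-(2,2,2-trichloroethoxycarbonyl)-3-vinyl-1,4-dihydropyridin-4-yl]acetic acid F6. Chiral chromatography gives the (4R)-acid F7, and esterification of F1 with F7 (EDC·HCl, DMAP) gives the acetonide-protected core bis(N-trichloroethoxycarbonyl-dihydropyridinylacetate) F8. Zn dust in AcOH/THF/H2O at rt removes both carbamates reductively to the acetonide-protected core bis(N-unsubstituted dihydropyridinylacetate) F9 (not isolated), which is a simple divinylamine and hydrolyses as an enamine in the same medium. Warming to 40 °C removes the acetonide and gives 21.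

3. Step 7. The oxyphosphonium ion of the hindered ring alcohol may undergo E2 elimination into the ring, or the alcohol may fail to be activated. The fallback sets out from 9 and rejoins at 11, replacing kinetic reduction plus inversion by a thermodynamically controlled reduction. Dissolving-metal reduction of 9 (Li, liquid NH3, t-BuOH, THF, −78 °C) gives the all-trans alcohol (1R,2R,3S,4R)-4-(2,2-dimethyl-1,3-dioxan-5-yl)-2-methyl-3-vinylcyclopentan-1-ol F10, and acetylation (Ac2O, pyridine, DMAP) gives 11.

**Further compounds**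

F1 | step 11 | (1R,2R,3S,4R)-4-(2,2-dimethyl-1,3-dioxan-5-yl)-3-(hydroxymethyl)-2-methylcyclopentan-1-ol | OC[C@@H]1[C@@H](C)[C@H](O)C[C@H]1C2COC(C)(C)OC2
F2 | step 11 | 1,1-bis(trimethylsilyloxy)ethene | C=C(O[Si](C)(C)C)O[Si](C)(C)C
F3 | step 11 | racemic 2-[1-(methoxycarbonyl)-3-vinyl-1,4-dihydropyridin-4-yl]acetic acid | C=CC1=CN(C(=O)OC)C=CC1CC(=O)O
F4 | step 11 | 2-[(4R)-1-(methoxycarbonyl)-3-vinyl-1,4-dihydropyridin-4-yl]acetic acid | C=CC1=CN(C(=O)OC)C=C[C@H]1CC(=O)O
F5 | step 12 | N-(2,2,2-trichloroethoxycarbonyl)-3-vinylpyridinium chloride | C=Cc1ccc[n+](C(=O)OCC(Cl)(Cl)Cl)c1.[Cl-]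
F6 | step 12 | racemic 2-[1-(2,2,2-trichloroethoxycarbonyl)-3-vinyl-1,4-dihydropyridin-4-yl]acetic acid | C=CC1=CN(C(=O)OCC(Cl)(Cl)Cl)C=CC1CC(=O)O
F7 | step 12 | 2-[(4R)-1-(2,2,2-trichloroethoxycarbonyl)-3-vinyl-1,4-dihydropyridin-4-yl]acetic acid | C=CC1=CN(C(=O)OCC(Cl)(Cl)Cl)C=C[C@H]1CC(=O)O
F8 | step 12 | acetonide-protected core bis{2-[(4R)-1-(2,2,2-trichloroethoxycarbonyl)-3-vinyl-1,4-dihydropyridin-4-yl]acetate} | C=CC1=CN(C(=O)OCC(Cl)(Cl)Cl)C=C[C@H]1CC(=O)OC[C@@H]2[C@@H](C)[C@H](OC(=O)C[C@@H]3C=CN(C(=O)OCC(Cl)(Cl)Cl)C=C3C=C)C[C@H]2C4COC(C)(C)OC4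
F9 | step 12 | acetonide-protected core bis{2-[(4R)-3-vinyl-1,4-dihydropyridin-4-yl]acetate} | C=CC1=CNC=C[C@H]1CC(=O)OC[C@@H]2[C@@H](C)[C@H](OC(=O)C[C@@H]3C=CNC=C3C=C)C[C@H]2C4COC(C)(C)OC4
F10 | step 7 | (1R,2R,3S,4R)-4-(2,2-dimethyl-1,3-dioxan-5-yl)-2-methyl-3-vinylcyclopentan-1-ol | CC1(C)OCC(CO1)[C@@H]2C[C@@H](O)[C@H](C)[C@H]2C=C
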